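The symmetric target (each ring: C1 bears benzylic C7, C2/C3 Br, C4/C5 OH, C6 H) is disconnected at both C5–O bonds, back to bis(3-bromo-4-hydroxybenzyl) ether. In each aromatic ring of this bis-phenol the C4 hydroxyl has C3 blocked by bromine and the para carbon C1 blocked by C7, so C5 is the only free ortho C–H. One IBX oxygenation with in-pot dithionite reduction therefore installs both C5 hydroxyls in a single two-directional operation. The bis-phenol comes from 3-bromo-4-hydroxybenzaldehyde by acetylation, silane reductive homo-etherification and aminolysis. A final bromination para to the new C5–OH puts bromine on C2 of both rings.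

Key step: step 4

Remark: the target has no stereocentre and no stereogenic axis; it is achiral with two identical halves. There is therefore no enantiomer to select, and the SMILES correctly carries no stereodescriptor.

Step 1
Reactants: 1 3-bromo-4-hydroxybenzaldehyde
Product: 2 4-acetoxy-3-bromobenzaldehyde (2-bromo-4-formylphenyl acetate)
Conditions: Ac2O (1.2 equiv), pyridine, 0 °C → rt
Reagents that add atoms: acetic anhydride, CC(=O)OC(C)=O
Why: Pyridine-promoted O-acetylation (nucleophilic acyl substitution) of the acidic ortho-bromophenol is fast, and the acetate is chosen because it lowers the electron density of the ring, which step 2 needs, and later leaves under neutral aminolysis.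

Step 2
Reactants: 2 4-acetoxy-3-bromobenzaldehyde (two molecules)
Product: 3 bis(4-acetoxy-3-bromobenzyl) ether
Conditions: Et3SiH (1.2 equiv per CHO), BiBr3 (5 mol %), MeCN, 0 °C → rt
Reagents that add atoms: none
Why: Lewis-acid-catalysed silane reductive homo-etherification of aromatic aldehydes (hydrosilylation of one aldehyde, condensation with a second to an oxocarbenium ion, hydride capture) is established for halogenated benzaldehydes, the acetoxy and bromo groups destabilise the benzylic cation enough that over-reduction and Friedel–Crafts benzylation should stay minor, and aryl acetate and aryl bromide are inert to these conditions.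

Step 3
Reactants: 3 bis(4-acetoxy-3-bromobenzyl) ether
Product: 4 bis(3-bromo-4-hydroxybenzyl) ether
Conditions: pyrrolidine (3 equiv), THF, 0 °C → rt; pH 6 phosphate buffer work-up
Reagents that add atoms: none
Why: Ester aminolysis of the activated aryl acetates (ortho-bromophenoxide is a good leaving group) runs without acid and without an alcohol solvent, so the solvolysis-prone 4-hydroxybenzyl ether link should not be exchanged.

Step 4
Reactants: 4 bis(3-bromo-4-hydroxybenzyl) ether; 5 2-iodoxybenzoic acid (IBX)
Product: 7 bis(3-bromo-4,5-dihydroxybenzyl) ether, via bis[(5-bromo-3,4-dioxocyclohexa-1,5-dien-1-yl)methyl] ether 6 (not isolated)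
Conditions: IBX (2.3 equiv), DMF (0.05 M), 0 °C → rt, dark; then aq Na2S2O4 (excess), 0 °C, same pot
Reagents that add atoms: IBX (compound 5), O=C1OI(=O)(O)c2ccccc12
Why: Each phenol oxygen exchanges onto iodine(V), the iodyl oxygen is delivered intramolecularly to the ortho carbon C5, and the resulting iodine(III) catecholate collapses to the ortho-quinone and 2-iodobenzoic acid, so one IBX per ring leads to bis(quinone) 6, which dithionite reduces at once to bis(catechol) 7. The closest known reaction type is the IBX ortho-oxygenation of 4-alkylphenols to ortho-quinones with reductive work-up to catechols, the chemical counterpart of tyrosinase. No ring closes and no stereocentre forms; the step makes the two C5–O bonds. Regioselectivity is fixed by the substrate, since at each C4 phenol C3 carries bromine and the para carbon C1 carries C7, which leaves C5 as the only ortho C–H. Chemoselectivity over C7–H oxidation rests on benzylic oxidation by IBX needing heat, while tautomerisation of the alkoxymethyl-quinone to a quinone methide (which would break the ether bridge) and quinone dimerisation are held back by dilute, aprotic, base-free conditions and reduction in the same pot at 0 °C. The bromine slows the oxygen transfer, which is why homogeneous DMF and a small excess of IBX are chosen over a suspension in methanol.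

Step 5
Reactants: 7 bis(3-bromo-4,5-dihydroxybenzyl) ether
Product: 8 bis(2,3-dibromo-4,5-dihydroxybenzyl) ether (target)
Conditions: NBS (2.05 equiv, portionwise), MeCN, −30 → 0 °C, dark; aq Na2S2O3/pH 6 buffer work-up, no alcohol solvents
Reagents that add atoms: N-bromosuccinimide, O=C1CCC(=O)N1Br
Why: Electrophilic aromatic bromination with NBS in MeCN is para-selective for phenols, C2 is para to the new C5–OH whereas C6 is only ortho to it (the orientation known for 5-bromovanillin-type and 3-bromo-4,5-dihydroxyaryl rings), each ring is deactivated after one bromination, and NBS releases succinimide instead of HBr so the 4-hydroxybenzyl ether should not be acidolysed.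

Compound list
1 | 3-bromo-4-hydroxybenzaldehyde | O=Cc1ccc(O)c(Br)c1 | starting material
2 | 4-acetoxy-3-bromobenzaldehyde | CC(=O)Oc1ccc(C=O)cc1Br | intermediate
3 | bis(4-acetoxy-3-bromobenzyl) ether | CC(=O)Oc1ccc(COCc2ccc(OC(C)=O)c(Br)c2)cc1Br | intermediate
4 | bis(3-bromo-4-hydroxybenzyl) ether | Oc1ccc(COCc2ccc(O)c(Br)c2)cc1Br | intermediate
5 | 2-iodoxybenzoic acid (IBX) | O=C1OI(=O)(O)c2ccccc12 | starting material
6 | bis[(5-bromo-3,4-dioxocyclohexa-1,5-dien-1-yl)methyl] ether (bis-ortho-quinone, not isolated) | O=C1C(=O)C=C(COCC2=CC(=O)C(=O)C(Br)=C2)C=C1Br | intermediate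
7 | bis(3-bromo-4,5-dihydroxybenzyl) ether | Oc1cc(COCc2cc(O)c(O)c(Br)c2)cc(Br)c1O | intermediate
8 | bis(2,3-dibromo-4,5-dihydroxybenzyl) ether | Oc1cc(COCc2cc(O)c(O)c(Br)c2Br)c(Br)c(Br)c1O | target

Total step count: 5. Longest linear sequence: 5.

Steps most likely to fail

1. Step 4.
- **Risk:** Ligand exchange and oxygen transfer may be slow on the bromine-deactivated phenols, so one ring stays unoxidised. The quinone rings may also tautomerise to quinone methides with loss of the ether bridge, or dimerise before reduction.
- **Fallback** (carbon-then-oxygen route to the same C5–O bonds, from 4 back to 7): Casnati–Skattebøl ortho-formylation of 4 (MgCl2, Et3N, paraformaldehyde, THF, reflux) can only strike C5. It should give bis(3-bromo-5-formyl-4-hydroxybenzyl) ether F1. Dakin oxidation of F1 (H2O2, aq NaOH, THF, 0 °C → rt, under N2) then replaces each formyl group by hydroxyl and returns to 7.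

2. Step 5.
- **Risk:** NBS may oxidise the free catechols to quinones. Ipso attack at C1 (para to C4–OH) may fragment the benzylic C–O link. Competing attack at C6, or a third bromination per ring, is also possible.
- **Fallback** (masked-phenol bromination, from 7 back to 8): Silylation (TBSCl, imidazole, DMF) should give bis[3-bromo-4,5-bis(tert-butyldimethylsilyloxy)benzyl] ether F2. F2 has no free hydroxyl to oxidise or to drive ipso fragmentation, and its bulky C5–OTBS shields C6. NBS in MeCN/CH2Cl2 at rt should then brominate C2 to give bis[2,3-dibromo-4,5-bis(tert-butyldimethylsilyloxy)benzyl] ether F3. TBAF buffered with AcOH (THF, 0 °C) releases 8.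

3. Step 2.
- **Risk:** C7 may be over-reduced to a methyl group. Friedel–Crafts benzylation by the ionised product may occur, or the reaction may stall after simple hydrosilylation.
- **Fallback** (stepwise Williamson assembly, from 1 back to 4, bypassing 2 and 3):
  - TIPSCl/imidazole/DMF gives 3-bromo-4-(triisopropylsilyloxy)benzaldehyde F4. TIPS is chosen over TBS because it resists alkoxide-induced silyl transfer.
  - NaBH4 (MeOH, 0 °C) gives [3-bromo-4-(triisopropylsilyloxy)phenyl]methanol F5.
  - Half of F5 is converted by the Appel reaction (CBr4, PPh3, CH2Cl2, 0 °C) into 3-bromo-4-(triisopropylsilyloxy)benzyl bromide F6.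
  - Williamson etherification of F5 with F6 (NaH, cat. Bu4NI, THF, 0 °C → rt) gives bis[3-bromo-4-(triisopropylsilyloxy)benzyl] ether F7.
  - TBAF/AcOH (THF, 0 °C) delivers 4.

Further compounds
F1 | step 4 | bis(3-bromo-5-formyl-4-hydroxybenzyl) ether | O=Cc1cc(COCc2cc(Br)c(O)c(C=O)c2)cc(Br)c1O
F2 | step 5 | bis[3-bromo-4,5-bis(tert-butyldimethylsilyloxy)benzyl] ether | CC(C)(C)[Si](C)(C)Oc1cc(COCc2cc(O[Si](C)(C)C(C)(C)C)c(O[Si](C)(C)C(C)(C)C)c(Br)c2)cc(Br)c1O[Si](C)(C)C(C)(C)C
F3 | step 5 | bis[2,3-dibromo-4,5-bis(tert-butyldimethylsilyloxy)benzyl] ether | CC(C)(C)[Si](C)(C)Oc1cc(COCc2cc(O[Si](C)(C)C(C)(C)C)c(O[Si](C)(C)C(C)(C)C)c(Br)c2Br)c(Br)c(Br)c1O[Si](C)(C)C(C)(C)C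
F4 | step 2 | 3-bromo-4-(triisopropylsilyloxy)benzaldehyde | CC(C)[Si](Oc1ccc(C=O)cc1Br)(C(C)C)C(C)C
F5 | step 2 | [3-bromo-4-(triisopropylsilyloxy)phenyl]methanol | CC(C)[Si](Oc1ccc(CO)cc1Br)(C(C)C)C(C)C
F6 | step 2 | 3-bromo-4-(triisopropylsilyloxy)benzyl bromide | CC(C)[Si](Oc1ccc(CBr)cc1Br)(C(C)C)C(C)C
F7 | step 2 | bis[3-bromo-4-(triisopropylsilyloxy)benzyl] ether | CC(C)[Si](Oc1ccc(COCc2ccc(O[Si](C(C)C)(C(C)C)C(C)C)c(Br)c2)cc1Br)(C(C)C)C(C)C
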